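**Retrosynthetic overview**

1. Feature: ring A (C1–C5 and C10, labdane numbering) carries at quaternary C10 the methyl C20 cis to the C6 chain on C5 and the acyl carbon C9 trans to it. C20 is therefore delivered from a C6 hydroxyl to a C1=C10 alkene that already bears C9.
2. Endgame disconnections: the benzyl ether on O3' of the glyceride; C9–C11 (ring A acid chloride plus an alkylzinc carrying C11–C15 and the 2-acetyl glyceride); C6=C7 (Horner–Wadsworth–Emmons, then hydrogenation).
3. Key disconnection: C10–C20 and C1–C20, by hydroxyl-directed Simmons–Smith cyclopropanation of the homoallylic alcohol, followed by hydrogenolysis of C1–C20 to the C10 methyl.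
4. The homoallylic alcohol: C5 is set by catalyst control (CBS reduction of a 2-(silyloxymethyl)enone) and 1,3-transfer in a Wittig–Still rearrangement, not by a resolution; C9 comes from formaldehyde and C6 from the stannane.
5. Ring order: ring A is bought as 4,4-dimethylcyclohex-2-en-1-one; the only ring made is the cyclopropane on C1/C10 (step 6), which is opened again in step 7.

Key step: step 6

Remark 1: labdane numbering is used for the diterpenoid part (C17 = ketone methyl, C6–C8 = oxobutyl chain, C11–C15 = hexanoate chain); glycerol atoms are primed, C1' carrying the diterpenoid acyl group.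
Remark 2: the target is read as the 1-acyl-2-acetyl-sn-glycerol; from (S)-solketal the free hydroxymethyl group must end as the free C3' hydroxyl, so it is benzylated and the acyl group is placed on the former acetal CH2–O.
Remark 3: O9 is carried as a triisopropylsilyl ether, which is bulky and weakly coordinating for the key step and has no aryl ring at risk under H2/PtO2/AcOH.

**Route**

Step 1
Reactants: 1 4,4-dimethylcyclohex-2-en-1-one; 2 formaldehyde
Product: 3 2-(hydroxymethyl)-4,4-dimethylcyclohex-2-en-1-one
Conditions: 37% aq. HCHO, DMAP (cat.), THF/H2O, rt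
Reagents that add atoms: none
Why: Morita–Baylis–Hillman hydroxymethylation, in which DMAP adds to C3 of the enone, the enolate so formed captures formaldehyde at C2 and the catalyst is expelled again, so that the future C9 is placed on the alkene carbon without creating a stereocentre.

Step 2
Reactants: 3 2-(hydroxymethyl)-4,4-dimethylcyclohex-2-en-1-one
Product: 4 4,4-dimethyl-2-({[tri(propan-2-yl)silyl]oxy}methyl)cyclohex-2-en-1-one
Conditions: i-Pr3SiCl, imidazole, DMF, 0 °C → rt
Reagents that add atoms: chlorotri(propan-2-yl)silane, CC(C)[Si](Cl)(C(C)C)C(C)C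
Why: Imidazole-mediated silylation of the primary allylic alcohol, chosen because the triisopropylsilyl ether survives KH, n-BuLi and acetic acid and cannot be reduced later by platinum and hydrogen.

Step 3
Reactants: 4 4,4-dimethyl-2-({[tri(propan-2-yl)silyl]oxy}methyl)cyclohex-2-en-1-one
Product: 5 (1S)-4,4-dimethyl-2-({[tri(propan-2-yl)silyl]oxy}methyl)cyclohex-2-en-1-ol
Conditions: (R)-Me-CBS oxazaborolidine (C18H20BNO, 10 mol%), BH3·SMe2, THF, −20 °C; aq. NH4Cl
Reagents that add atoms: none
Why: Corey–Bakshi–Shibata reduction, in which the enone binds the oxazaborolidine–borane complex with its substituted alkenyl arm as the large group, so that the (R)-catalyst should deliver hydride to the face giving the (1S)-carbinol, the stereocentre that is later relayed to C5.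

Step 4
Reactants: 5 (1S)-4,4-dimethyl-2-({[tri(propan-2-yl)silyl]oxy}methyl)cyclohex-2-en-1-ol; 6 tributyl(iodomethyl)stannane
Product: 7 tributyl({[(1S)-4,4-dimethyl-2-({[tri(propan-2-yl)silyl]oxy}methyl)cyclohex-2-en-1-yl]oxy}methyl)stannane
Conditions: KH, 18-crown-6 (cat.), THF, 0 °C → rt
Reagents that add atoms: none
Why: Williamson etherification of the potassium alkoxide with the unhindered primary iodide, which leaves the carbinol centre untouched, while migration of the bulky silyl group from the primary to the secondary oxygen is not expected.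

Step 5
Reactants: 7 tributyl({[(1S)-4,4-dimethyl-2-({[tri(propan-2-yl)silyl]oxy}methyl)cyclohex-2-en-1-yl]oxy}methyl)stannane
Product: 9 [(1R)-6,6-dimethyl-2-({[tri(propan-2-yl)silyl]oxy}methyl)cyclohex-2-en-1-yl]methanol, via lithiomethyl ether 8 (not isolated)
Conditions: n-BuLi, THF, −78 °C → −30 °C; then H2O
Reagents that add atoms: none
Why: Wittig–Still [2,3]-sigmatropic rearrangement, in which tin–lithium exchange gives the α-alkoxymethyllithium 8 that bonds to C5 suprafacially across the allyl unit, so that the (1S) C–O centre is transferred to (R)-C5, the alkene moves to C1=C10 and the new hydroxymethyl group is C6.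

Step 6
Reactants: 9 [(1R)-6,6-dimethyl-2-({[tri(propan-2-yl)silyl]oxy}methyl)cyclohex-2-en-1-yl]methanol; 10 diiodomethane
Product: 12 [(1R,2R,6R)-3,3-dimethyl-1-({[tri(propan-2-yl)silyl]oxy}methyl)bicyclo[4.1.0]heptan-2-yl]methanol (cyclopropane CH2 cis to the hydroxymethyl group), via iodomethylzinc alkoxide 11 (not isolated)
Conditions: Et2Zn (3 equiv), CH2I2 (3 equiv), CH2Cl2, −10 °C → rt; aq. NH4Cl
Reagents that add atoms: none
Why: Et2Zn and CH2I2 give ethyl(iodomethyl)zinc, which is protonated by the C6 hydroxyl to the (iodomethyl)zinc alkoxide 11; its carbenoid carbon is thereby held over the face of the C1=C10 alkene that carries the C5 hydroxymethyl group and is transferred in a concerted butterfly transition state in which C10–C20 and C1–C20 form together while iodide passes to zinc. The closest known reaction type is the hydroxyl-directed Simmons–Smith cyclopropanation in its Furukawa form, as applied to cycloalkenyl carbinols. The three-membered ring is closed by a stereospecific syn [2+1] addition across C1=C10, which gives a cis-fused bicyclo[4.1.0]heptane. The new stereocentres C10 and C1 are both controlled by the existing centre C5 through the O–Zn tether, so that C20 enters cis to C6, and the syn addition ties the configuration of C1 to that of C10. The selectivity needed is facial: it is secured by the pseudoaxial position that A(1,2) strain with the C10 substituent imposes on the hydroxymethyl group, which places the zinc alkoxide directly over the alkene, by the rate advantage of alkoxide-bound carbenoid over unbound reagent, and by the bulky, weakly coordinating silyl ether on O9, which cannot guide zinc to the opposite face.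

Step 7
Reactants: 12 [(1R,2R,6R)-3,3-dimethyl-1-({[tri(propan-2-yl)silyl]oxy}methyl)bicyclo[4.1.0]heptan-2-yl]methanol
Product: 13 [(1R,2R)-2,6,6-trimethyl-2-({[tri(propan-2-yl)silyl]oxy}methyl)cyclohexyl]methanol (C10 methyl cis to the hydroxymethyl group)
Conditions: H2 (3 atm), PtO2, AcOH, rt
Reagents that add atoms: none
Why: Catalytic hydrogenolysis of a cyclopropane over Adams catalyst, which cleaves the least substituted and least hindered bond C1–C20 with release of ring strain, so that C20 remains on C10 as a methyl cis to C6 and the configuration fixed at C10 in step 6 is kept.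

Step 8
Reactants: 13 [(1R,2R)-2,6,6-trimethyl-2-({[tri(propan-2-yl)silyl]oxy}methyl)cyclohexyl]methanol
Product: 14 (1R,2R)-2,6,6-trimethyl-2-({[tri(propan-2-yl)silyl]oxy}methyl)cyclohexane-1-carbaldehyde
Conditions: Dess–Martin periodinane, CH2Cl2, 0 °C → rt
Reagents that add atoms: none
Why: Dess–Martin oxidation of the primary alcohol to the aldehyde under near-neutral conditions, under which the C5 hydrogen, flanked by two quaternary carbons, should not enolise and C5 keeps its configuration.

Step 9
Reactants: 14 (1R,2R)-2,6,6-trimethyl-2-({[tri(propan-2-yl)silyl]oxy}methyl)cyclohexane-1-carbaldehyde; 15 dimethyl (2-oxopropyl)phosphonate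
Product: 16 (3E)-4-[(1R,2R)-2,6,6-trimethyl-2-({[tri(propan-2-yl)silyl]oxy}methyl)cyclohexyl]but-3-en-2-one
Conditions: NaH, THF, 0 °C → 50 °C
Reagents that add atoms: none
Why: Horner–Wadsworth–Emmons olefination, in which the small sodium ketophosphonate anion adds to the hindered aldehyde and syn-elimination of dimethyl phosphate gives the (E)-enone that carries C7, C8 and the C17 methyl.

Step 10
Reactants: 16 (3E)-4-[(1R,2R)-2,6,6-trimethyl-2-({[tri(propan-2-yl)silyl]oxy}methyl)cyclohexyl]but-3-en-2-one
Product: 17 4-[(1R,2R)-2,6,6-trimethyl-2-({[tri(propan-2-yl)silyl]oxy}methyl)cyclohexyl]butan-2-one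
Conditions: H2 (1 atm), 10% Pd/C, EtOAc, rt
Reagents that add atoms: none
Why: Heterogeneous hydrogenation of the conjugated disubstituted C6=C7 bond, which is fast over palladium while the ketone and the silyl ether are inert, and which creates no stereocentre.

Step 11
Reactants: 17 4-[(1R,2R)-2,6,6-trimethyl-2-({[tri(propan-2-yl)silyl]oxy}methyl)cyclohexyl]butan-2-one
Product: 18 4-[(1R,2R)-2-(hydroxymethyl)-2,6,6-trimethylcyclohexyl]butan-2-one
Conditions: Bu4NF, AcOH, THF, rt
Reagents that add atoms: none
Why: Fluoride-induced desilylation driven by the strong Si–F bond, buffered with acetic acid so that the methyl ketone is not exposed to basic fluoride.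

Step 12
Reactants: 18 4-[(1R,2R)-2-(hydroxymethyl)-2,6,6-trimethylcyclohexyl]butan-2-one
Product: 19 (1R,2R)-1,3,3-trimethyl-2-(3-oxobutyl)cyclohexane-1-carbaldehyde
Conditions: Dess–Martin periodinane, CH2Cl2, rt
Reagents that add atoms: none
Why: Dess–Martin oxidation of the neopentyl-type primary alcohol, giving an aldehyde on quaternary C10 that cannot enolise and a 1,6-keto aldehyde that should not undergo aldol closure in the absence of base or amine.

Step 13
Reactants: 19 (1R,2R)-1,3,3-trimethyl-2-(3-oxobutyl)cyclohexane-1-carbaldehyde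
Product: 20 (1R,2R)-1,3,3-trimethyl-2-(3-oxobutyl)cyclohexane-1-carboxylic acid
Conditions: NaClO2, NaH2PO4, 2-methylbut-2-ene, t-BuOH/H2O, rt
Reagents that add atoms: sodium chlorite, [Na+].[O-]Cl=O
Why: Pinnick (Lindgren) oxidation, in which chlorous acid oxidises only the aldehyde to the carboxylic acid while 2-methylbut-2-ene traps the hypochlorous acid that would otherwise chlorinate the methyl ketone.

Step 14
Reactants: 21 monomethyl (R)-3-methylglutarate
Product: 23 (4R)-4-methyloxan-2-one, via hydroxy ester 22 (not isolated)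
Conditions: BH3·SMe2, THF, −10 °C → rt; aq. work-up; then TsOH·H2O (cat.), CH2Cl2, rt
Reagents that add atoms: none
Why: Borane reduces the free carboxylic acid through its acyloxyborane much faster than the methyl ester, and acid-catalysed lactonisation of hydroxy ester 22 then closes the six-membered lactone without touching the methyl-bearing stereocentre, whose acid-derived arm becomes C11–C12 of the target.

Step 15
Reactants: 23 (4R)-4-methyloxan-2-one
Product: 25 (3S)-5-iodo-3-methylpentanoic acid, via trimethylsilyl ester 24 (not isolated)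
Conditions: Me3SiI, CH2Cl2, rt; then H2O
Reagents that add atoms: iodotrimethylsilane, C[Si](C)(C)I
Why: Lactone cleavage with iodotrimethylsilane, in which silylation of the carbonyl oxygen lets iodide open the ring by SN2 attack at the O–CH2 carbon (C11), and hydrolysis of silyl ester 24 on work-up frees the acid.

Step 16
Reactants: 26 (S)-solketal
Product: 27 (4S)-4-[(benzyloxy)methyl]-2,2-dimethyl-1,3-dioxolane
Conditions: NaH, BnBr, Bu4NI (cat.), THF, 0 °C → rt
Reagents that add atoms: benzyl bromide, BrCc1ccccc1
Why: Williamson benzylation of the only free hydroxyl, which marks the carbon that must carry the free C3' hydroxyl of the target and does not involve the stereocentre.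

Step 17
Reactants: 27 (4S)-4-[(benzyloxy)methyl]-2,2-dimethyl-1,3-dioxolane
Product: 28 (2R)-3-(benzyloxy)propane-1,2-diol
Conditions: AcOH/H2O (4:1), 50 °C
Reagents that add atoms: none
Why: Acid-catalysed hydrolysis of the isopropylidene acetal, which breaks only acetal C–O bonds so that the configuration at C2' is retained and a primary and a secondary hydroxyl are released.

Step 18
Reactants: 25 (3S)-5-iodo-3-methylpentanoic acid; 28 (2R)-3-(benzyloxy)propane-1,2-diol
Product: 29 (2S)-3-(benzyloxy)-2-hydroxypropyl (3S)-5-iodo-3-methylpentanoate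
Conditions: DCC, DMAP (cat.), CH2Cl2, −20 °C → 0 °C
Reagents that add atoms: none
Why: Steglich esterification, in which the acylpyridinium ion formed from the O-acylisourea reacts with the unhindered primary hydroxyl of the diol faster than with the secondary one at low temperature, which puts the acyl group on C1'.

Step 19
Reactants: 29 (2S)-3-(benzyloxy)-2-hydroxypropyl (3S)-5-iodo-3-methylpentanoate; 30 acetic anhydride
Product: 31 (2S)-2-(acetyloxy)-3-(benzyloxy)propyl (3S)-5-iodo-3-methylpentanoate
Conditions: Et3N, DMAP (cat.), CH2Cl2, 0 °C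
Reagents that add atoms: none
Why: DMAP-catalysed acetylation of the remaining secondary hydroxyl with retention at C2', carried out cold and briefly so that the primary iodide is not quaternised by the amine.

Step 20
Reactants: 20 (1R,2R)-1,3,3-trimethyl-2-(3-oxobutyl)cyclohexane-1-carboxylic acid
Product: 32 (1R,2R)-1,3,3-trimethyl-2-(3-oxobutyl)cyclohexane-1-carbonyl chloride
Conditions: (COCl)2, DMF (cat.), CH2Cl2, 0 °C → rt; evaporation, used at once
Reagents that add atoms: oxalyl chloride, O=C(Cl)C(Cl)=O
Why: Conversion of the hindered acid into its chloride through the Vilsmeier-type chloroiminium salt formed from oxalyl chloride and DMF, with only gaseous by-products and no enolisable position next to C9.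

Step 21
Reactants: 31 (2S)-2-(acetyloxy)-3-(benzyloxy)propyl (3S)-5-iodo-3-methylpentanoate; 32 (1R,2R)-1,3,3-trimethyl-2-(3-oxobutyl)cyclohexane-1-carbonyl chloride
Product: 34 (2S)-2-(acetyloxy)-3-(benzyloxy)propyl (3R)-3-methyl-6-oxo-6-[(1R,2R)-1,3,3-trimethyl-2-(3-oxobutyl)cyclohexyl]hexanoate, via alkylzinc iodide 33 (not isolated)
Conditions: Zn dust (activated with BrCH2CH2Br and Me3SiCl), LiCl, THF, 40 °C; then 32, Pd(PPh3)4 (5 mol%), THF, 0 °C → rt
Reagents that add atoms: none
Why: Negishi acylation, in which zinc inserts into the primary C–I bond without touching the esters, zerovalent palladium adds oxidatively to the acyl chloride, and transmetalation and reductive elimination form the C9–C11 bond, while the alkylzinc is too unreactive to attack the ketones or esters, so that the ketone is formed without over-addition.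

Step 22
Reactants: 34 (2S)-2-(acetyloxy)-3-(benzyloxy)propyl (3R)-3-methyl-6-oxo-6-[(1R,2R)-1,3,3-trimethyl-2-(3-oxobutyl)cyclohexyl]hexanoate
Product: 35 (2S)-2-(acetyloxy)-3-hydroxypropyl (3R)-3-methyl-6-oxo-6-[(1R,2R)-1,3,3-trimethyl-2-(3-oxobutyl)cyclohexyl]hexanoate (CNP0287223.1)
Conditions: H2 (1 atm), 10% Pd/C, EtOAc, rt
Reagents that add atoms: none
Why: Hydrogenolysis of the benzyl ether over palladium under neutral conditions in an aprotic solvent, which leaves the two ketones and both esters untouched and avoids migration of the acetyl group from O2' to the freed O3'.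

**Compound list**

1 | 4,4-dimethylcyclohex-2-en-1-one | CC1(C)CCC(=O)C=C1 | starting material
2 | formaldehyde | C=O | starting material
3 | 2-(hydroxymethyl)-4,4-dimethylcyclohex-2-en-1-one | CC1(C)CCC(=O)C(CO)=C1 | intermediate
4 | 4,4-dimethyl-2-({[tri(propan-2-yl)silyl]oxy}methyl)cyclohex-2-en-1-one | CC1(C)CCC(=O)C(CO[Si](C(C)C)(C(C)C)C(C)C)=C1 | intermediate
5 | (1S)-4,4-dimethyl-2-({[tri(propan-2-yl)silyl]oxy}methyl)cyclohex-2-en-1-ol | O[C@H]1CCC(C)(C)C=C1CO[Si](C(C)C)(C(C)C)C(C)C | intermediate
6 | tributyl(iodomethyl)stannane | CCCC[Sn](CCCC)(CCCC)CI | starting material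
7 | tributyl({[(1S)-4,4-dimethyl-2-({[tri(propan-2-yl)silyl]oxy}methyl)cyclohex-2-en-1-yl]oxy}methyl)stannane | CCCC[Sn](CCCC)(CCCC)CO[C@H]1CCC(C)(C)C=C1CO[Si](C(C)C)(C(C)C)C(C)C | intermediate
8 | ({[(1S)-4,4-dimethyl-2-({[tri(propan-2-yl)silyl]oxy}methyl)cyclohex-2-en-1-yl]oxy}methyl)lithium | [Li]CO[C@H]1CCC(C)(C)C=C1CO[Si](C(C)C)(C(C)C)C(C)C | intermediate (not isolated)
9 | [(1R)-6,6-dimethyl-2-({[tri(propan-2-yl)silyl]oxy}methyl)cyclohex-2-en-1-yl]methanol | OC[C@@H]1C(C)(C)CCC=C1CO[Si](C(C)C)(C(C)C)C(C)C | intermediate (key-step precursor)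
10 | diiodomethane | ICI | starting material
11 | (iodomethyl)zinc alkoxide of 9 | IC[Zn]OC[C@@H]1C(C)(C)CCC=C1CO[Si](C(C)C)(C(C)C)C(C)C | intermediate (not isolated)
12 | [(1R,2R,6R)-3,3-dimethyl-1-({[tri(propan-2-yl)silyl]oxy}methyl)bicyclo[4.1.0]heptan-2-yl]methanol | OC[C@@H]1C(C)(C)CC[C@@H]2C[C@]12CO[Si](C(C)C)(C(C)C)C(C)C | intermediate (key-step product)
13 | [(1R,2R)-2,6,6-trimethyl-2-({[tri(propan-2-yl)silyl]oxy}methyl)cyclohexyl]methanol | OC[C@@H]1C(C)(C)CCC[C@@]1(C)CO[Si](C(C)C)(C(C)C)C(C)C | intermediate
14 | (1R,2R)-2,6,6-trimethyl-2-({[tri(propan-2-yl)silyl]oxy}methyl)cyclohexane-1-carbaldehyde | O=C[C@@H]1C(C)(C)CCC[C@@]1(C)CO[Si](C(C)C)(C(C)C)C(C)C | intermediate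
15 | dimethyl (2-oxopropyl)phosphonate | COP(=O)(CC(C)=O)OC | starting material
16 | (3E)-4-[(1R,2R)-2,6,6-trimethyl-2-({[tri(propan-2-yl)silyl]oxy}methyl)cyclohexyl]but-3-en-2-one | CC(=O)/C=C/[C@@H]1C(C)(C)CCC[C@@]1(C)CO[Si](C(C)C)(C(C)C)C(C)C | intermediate
17 | 4-[(1R,2R)-2,6,6-trimethyl-2-({[tri(propan-2-yl)silyl]oxy}methyl)cyclohexyl]butan-2-one | CC(=O)CC[C@@H]1C(C)(C)CCC[C@@]1(C)CO[Si](C(C)C)(C(C)C)C(C)C | intermediate
18 | 4-[(1R,2R)-2-(hydroxymethyl)-2,6,6-trimethylcyclohexyl]butan-2-one | CC(=O)CC[C@@H]1C(C)(C)CCC[C@@]1(C)CO | intermediate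
19 | (1R,2R)-1,3,3-trimethyl-2-(3-oxobutyl)cyclohexane-1-carbaldehyde | CC(=O)CC[C@@H]1C(C)(C)CCC[C@@]1(C)C=O | intermediate
20 | (1R,2R)-1,3,3-trimethyl-2-(3-oxobutyl)cyclohexane-1-carboxylic acid | CC(=O)CC[C@@H]1C(C)(C)CCC[C@@]1(C)C(=O)O | intermediate
21 | monomethyl (R)-3-methylglutarate | OC(=O)C[C@@H](C)CC(=O)OC | starting material
22 | methyl (3R)-5-hydroxy-3-methylpentanoate | OCC[C@@H](C)CC(=O)OC | intermediate (not isolated)
23 | (4R)-4-methyloxan-2-one | C[C@@H]1CCOC(=O)C1 | intermediate
24 | trimethylsilyl (3S)-5-iodo-3-methylpentanoate | ICC[C@@H](C)CC(=O)O[Si](C)(C)C | intermediate (not isolated)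
25 | (3S)-5-iodo-3-methylpentanoic acid | ICC[C@@H](C)CC(=O)O | intermediate
26 | (S)-solketal | CC1(C)OC[C@H](CO)O1 | starting material
27 | (4S)-4-[(benzyloxy)methyl]-2,2-dimethyl-1,3-dioxolane | CC1(C)OC[C@H](COCc2ccccc2)O1 | intermediate
28 | (2R)-3-(benzyloxy)propane-1,2-diol | OC[C@H](COCc1ccccc1)O | intermediate
29 | (2S)-3-(benzyloxy)-2-hydroxypropyl (3S)-5-iodo-3-methylpentanoate | ICC[C@@H](C)CC(=O)OC[C@H](COCc1ccccc1)O | intermediate
30 | acetic anhydride | CC(=O)OC(C)=O | starting material
31 | (2S)-2-(acetyloxy)-3-(benzyloxy)propyl (3S)-5-iodo-3-methylpentanoate | ICC[C@@H](C)CC(=O)OC[C@H](COCc1ccccc1)OC(C)=O | intermediate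
32 | (1R,2R)-1,3,3-trimethyl-2-(3-oxobutyl)cyclohexane-1-carbonyl chloride | CC(=O)CC[C@@H]1C(C)(C)CCC[C@@]1(C)C(Cl)=O | intermediate
33 | {(3S)-5-[(2S)-2-(acetyloxy)-3-(benzyloxy)propoxy]-3-methyl-5-oxopentyl}zinc iodide | I[Zn]CC[C@@H](C)CC(=O)OC[C@H](COCc1ccccc1)OC(C)=O | intermediate (not isolated)
34 | (2S)-2-(acetyloxy)-3-(benzyloxy)propyl (3R)-3-methyl-6-oxo-6-[(1R,2R)-1,3,3-trimethyl-2-(3-oxobutyl)cyclohexyl]hexanoate | CC(=O)CC[C@@H]1C(C)(C)CCC[C@@]1(C)C(=O)CC[C@@H](C)CC(=O)OC[C@H](COCc2ccccc2)OC(C)=O | intermediate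
35 | (2S)-2-(acetyloxy)-3-hydroxypropyl (3R)-3-methyl-6-oxo-6-[(1R,2R)-1,3,3-trimethyl-2-(3-oxobutyl)cyclohexyl]hexanoate | CC(=O)CC[C@@H]1C(C)(C)CCC[C@@]1(C)C(=O)CC[C@@H](C)CC(=O)OC[C@H](CO)OC(C)=O | target

**Step count**

Total: 22 steps. Longest linear sequence: 16 steps (steps 1–13, 20, 21, 22).

**Steps most likely to fail**

Step 6 (key step). Methylene transfer from carbenoid that is not bound to the C6 alkoxide, or over the less encumbered face anti to the C5 hydroxymethyl group, would erode the cis relation of C20 and C6. The fallback replaces substrate direction through O6 by reagent control through the allylic O9 hydroxyl. It sets out from 9. Acetylation (Ac2O, pyridine) should give [(1R)-6,6-dimethyl-2-({[tri(propan-2-yl)silyl]oxy}methyl)cyclohex-2-en-1-yl]methyl acetate F1. HF·pyridine in THF should then free the allylic alcohol [(1R)-2-(hydroxymethyl)-6,6-dimethylcyclohex-2-en-1-yl]methyl acetate F2. Charette cyclopropanation (Zn(CH2I)2·DME, CH2Cl2) in the presence of 2-butyl-N,N,N',N'-tetramethyl-1,3,2-dioxaborolane-4,5-dicarboxamide, using the enantiomer whose established sense of induction for allylic alcohols places the methylene on the C6 face, should give [(1R,2R,6R)-1-(hydroxymethyl)-3,3-dimethylbicyclo[4.1.0]heptan-2-yl]methyl acetate F3. Silylation (i-Pr3SiOTf, 2,6-lutidine) should give [(1R,2R,6R)-3,3-dimethyl-1-({[tri(propan-2-yl)silyl]oxy}methyl)bicyclo[4.1.0]heptan-2-yl]methyl acetate F4. K2CO3 in MeOH removes the acetate and the route is rejoined at 12.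

Step 9. Addition of the stabilised phosphonate anion to an aldehyde flanked by two quaternary carbons may be too slow, and forcing it invites enolisation at C5. The fallback uses a smaller and more reactive nucleophile in an aldol addition followed by dehydration. It sets out from 14. The lithium enolate of acetone (LDA, acetone, THF, −78 °C) should give 4-hydroxy-4-[(1R,2R)-2,6,6-trimethyl-2-({[tri(propan-2-yl)silyl]oxy}methyl)cyclohexyl]butan-2-one F5 as a mixture of C6 epimers. MsCl and Et3N should give the mesylate 4-oxo-1-[(1R,2R)-2,6,6-trimethyl-2-({[tri(propan-2-yl)silyl]oxy}methyl)cyclohexyl]butan-2-yl methanesulfonate F6. DBU then eliminates it to the (E)-enone, and the route is rejoined at 16.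

Step 21. Acyl transfer to the α-quaternary acid chloride may be slower than protonolysis or homocoupling of the alkylzinc, or the acylpalladium intermediate may lose CO. The fallback forms the C9–C11 bond by 1,2-addition to the aldehyde and oxidises afterwards. It sets out from keto aldehyde 19 and iodide 31. Chromium dichloride with catalytic cobalt phthalocyanine (C32H16CoN8) in DMF should generate the alkylchromium reagent, which adds to aldehydes in preference to ketones and esters, and give (2S)-2-(acetyloxy)-3-(benzyloxy)propyl (3R)-6-hydroxy-3-methyl-6-[(1R,2R)-1,3,3-trimethyl-2-(3-oxobutyl)cyclohexyl]hexanoate F7 as a mixture of C9 epimers. Dess–Martin oxidation then gives the ketone, and the route is rejoined at 34.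

**Further compounds**

F1 | step 6 | [(1R)-6,6-dimethyl-2-({[tri(propan-2-yl)silyl]oxy}methyl)cyclohex-2-en-1-yl]methyl acetate | CC(=O)OC[C@@H]1C(C)(C)CCC=C1CO[Si](C(C)C)(C(C)C)C(C)C
F2 | step 6 | [(1R)-2-(hydroxymethyl)-6,6-dimethylcyclohex-2-en-1-yl]methyl acetate | CC(=O)OC[C@@H]1C(C)(C)CCC=C1CO
F3 | step 6 | [(1R,2R,6R)-1-(hydroxymethyl)-3,3-dimethylbicyclo[4.1.0]heptan-2-yl]methyl acetate | CC(=O)OC[C@@H]1C(C)(C)CC[C@@H]2C[C@]12CO
F4 | step 6 | [(1R,2R,6R)-3,3-dimethyl-1-({[tri(propan-2-yl)silyl]oxy}methyl)bicyclo[4.1.0]heptan-2-yl]methyl acetate | CC(=O)OC[C@@H]1C(C)(C)CC[C@@H]2C[C@]12CO[Si](C(C)C)(C(C)C)C(C)C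
F5 | step 9 | 4-hydroxy-4-[(1R,2R)-2,6,6-trimethyl-2-({[tri(propan-2-yl)silyl]oxy}methyl)cyclohexyl]butan-2-one | CC(=O)CC(O)[C@@H]1C(C)(C)CCC[C@@]1(C)CO[Si](C(C)C)(C(C)C)C(C)C
F6 | step 9 | 4-oxo-1-[(1R,2R)-2,6,6-trimethyl-2-({[tri(propan-2-yl)silyl]oxy}methyl)cyclohexyl]butan-2-yl methanesulfonate | CC(=O)CC(OS(C)(=O)=O)[C@@H]1C(C)(C)CCC[C@@]1(C)CO[Si](C(C)C)(C(C)C)C(C)C
F7 | step 21 | (2S)-2-(acetyloxy)-3-(benzyloxy)propyl (3R)-6-hydroxy-3-methyl-6-[(1R,2R)-1,3,3-trimethyl-2-(3-oxobutyl)cyclohexyl]hexanoate | CC(=O)CC[C@@H]1C(C)(C)CCC[C@@]1(C)C(O)CC[C@@H](C)CC(=O)OC[C@H](COCc2ccccc2)OC(C)=O
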